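Start from a ratio: the charge of free monomer over the charge of initiator, 20.0 monomer units per initiator molecule. This is the ceiling length of epsilon and beta, provided each initiator molecule begins one chain and transfer agent begins none.

| setting | west | north-west | epsilon | beta |
|---|---|---|---|---|
| free monomer | 17 mM (fed, over 4.0 d) | 17 mM (fed, over 4.0 d) | 17 mM (fed, over 4.0 d) | 17 mM (fed, over 4.0 d) |
| transfer agent | 0.51 mM | 0.51 mM | 0.510 mM | 0.510 mM |
| initiator | 0.57 mM | 1.3 mM | 0.85 mM | 0.85 mM |
| remark | run made earlier | run made earlier |  |  |
| time |  |  | 10 d | 5.0 d |

| run | time / d | monomer in chains / % | free monomer / % |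
|---|---|---|---|
| west | 0.333 | 0.4 | 8.3 |
| west | 0.833 | 2.0 | 19.0 |
| west | 1.67 | 8.7 | 34.1 |
| west | 2.50 | 15.0 | 46.9 |
| west | 4.00 | 33.6 | 66.3 |
| west | 5.00 | 45.7 | 54.5 |
| west | 6.00 | 54.9 | 45.1 |
| north-west | 0.833 | 4.4 | 18.1 |
| north-west | 1.67 | 14.1 | 27.6 |
| north-west | 2.50 | 28.8 | 33.9 |
| north-west | 3.00 | 37.8 | 37.2 |
| north-west | 4.00 | 57.4 | 40.9 |
| north-west | 5.00 | 74.2 | 26.0 |
| north-west | 6.00 | 83.0 | 15.9 |

(readings scatter by 0.5 percentage points)

- the average divides the monomer in chains by the number of chains begun, living and dead together
- the earlier runs do not show the number of chains; that part of a forecast is a guess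
- percentages count the whole charge, also what has not yet gone in

- which of the two ends with the longer chains by the average number of monomer units in a chain (chains begun, living or dead) ("neither" if they lie within 10 %) (epsilon / beta / neither)
- average number of monomer units in a chain (chains begun, living or dead) at the end, epsilon
- average number of monomer units in a chain (chains begun, living or dead) at the end, beta

Follow one molecule of transfer agent to its fork: does it begin a chain, or merely end one? The chain count is unseen, so your answer is a guess, but the rates give a hint. After the feed, free monomer decays with a pseudo-first-order constant of 0.193 d⁻¹ as read in the west run and 0.472 d⁻¹ in the north-west run. Their ratio is 0.409. The ratio of [initiator] is 0.438, and with transfer agent counted in it is 0.597. So I count chains by [initiator] charged, and length is the ceiling times the fraction in chains.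

Now draw the curve that epsilon and beta share, since they differ in reading time. Scaled to their [initiator], the constant is 0.302 d⁻¹. Free monomer starts rising at the feed rate, 4.25 mM d⁻¹, and bends towards 14.1 mM. The feed stops at 4.0 d, with by my reckoning 9.86 mM standing, less than that level: this knee lies at 58.0 % of the charge. Free monomer then decays, and by my reckoning monomer in chains equals it at 4.49 d, where length is 10.0. At 5.0 d I get 11.4, at 10 d 18.1, and the curve flattens towards 20.0.

The forecast names epsilon, with 12 for epsilon and 8.5 for beta, counting “0.85 mM from initiator plus most of the 0.51 mM transfer agent”. It agrees with my direction and differs from me in the count of chains.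

The simulation gives epsilon as the longer, at 17.8 against 11.9 for beta.

    free monomer + initiator → living end + monomer in chains (k = 14.1 M⁻¹ h⁻¹)
    free monomer + living end → monomer in chains + living end, rate k2*[living end]*[free monomer] (k = 20.7 M⁻¹ h⁻¹)
    living end + transfer agent → dead chain (kL = 11.0 M⁻¹ h⁻¹)
    monomer in chains → over-reaction product (k = 1.23 × 10⁻⁵ h⁻¹)

Beta falls short of epsilon because it is read earlier: the same flask at 10 d gives 17.8, with 88.8 % of the charge in chains against 59.6 %. In epsilon, living end and dead chain add up to 0.850 mM, as much as the initiator charge, so the ceiling times the fraction in chains gives 17.8. A neighbouring flask, which is beta with 1.3 mM of transfer agent, still counts 0.850 mM of chains at 5.0 d, and the ceiling times its 47.6 % in chains gives 9.52, against a simulated length of 9.53.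

The readings stem from a simulated flask from invented constants, and the scatter is random.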